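The data are calculated for an exercise; noise was put on by code.

1. I began with the easy step of laying out the flask, the two runs and what was asked of Friday's flask.

| flask | J | Q | remark | time |
|---|---|---|---|---|
| Friday's | 0.090 M | 1.8 equiv | the very flask that is asked about, followed so far |  |
| Wednesday's | 0.060 M | 1.8 equiv | run made earlier |  |
| flask | 0.090 M | 1.80 equiv |  | 5.0 d |

- Friday's (time / h: X / %, D / %): 1.33: 57, 4; 3.00: 61, 5; 6.00: 51, 6; 10.0: 41, 4
- Wednesday's (time / h: X / %, D / %): 12.0: 39, 5; 25.0: 22, 3; 40.0: 17, 4; 50.0: 18, 6

(each reading ± 2 percentage points)



- ratio of X to D at 2.5 min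
- ratio of X to D at 2.0 h
- ratio of X to D at 5.0 d
- which of X and D there is more of at 5.0 d

2. The decision was whether to charge more Q to favour X over D in Friday's recipe.

3. I divided Friday's first X reading by its first D reading and got 14.3. This is my selectivity factor: the rate at which X forms divided by the rate at which D forms, read as the ratio of what has formed so far.

4. One standard deviation either way on D, with X held at its reading, puts this ratio between 9.50 and 28.5.

5. I assumed that each product forms from one J and one Q. Both forward rates then carry the same concentrations, so time and charges drop out when one forward rate is divided by the other.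

6. I therefore committed to 14.3 at 2.5 min, set no figure for later times, and expected more Q to leave the early ratio unchanged. I would not charge extra Q for the sake of that ratio.

7. The forecast gave 15 at 2.5 min, 13 at 2.0 h and 3.5 at 5.0 d, with X ahead, and held that “D looks like a parallel minor product from J”. My 14.3 stood below its first figure.

8. Friday's flask gave 22.0 at 2.5 min, 16.0 at 2.0 h and 1.95 at 5.0 d, with X ahead at 8.83 % against 4.53 % of D.

    J + Q ⇌ X (K = 50.0 /M, k = 0.140 /M/min)
    J + Q ⇌ D (K = 18.0 /M, k = 0.00630 /M/min)
    J + X → G (k = 0.0580 /M/min)
    Q → Z (k = 9.20 × 10⁻⁷ /min)

Each forward step does take one J and one Q, and at the start the step to X uses Q 22 times as fast as the step to D, counting each forward rate alone. In the neighbour flask, charged with 7.20 equiv of Q, the division behind my reading of 14.3 cancels Q, so I reckoned its ratio at 2.5 min at the 22.0 of Friday's flask, and it gave 22.0. At 5.0 d the neighbour flask's ratio was 2.33, with X at 27.7 % and D at 11.9 %.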